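The route rests on disconnecting C2–C3 of flavanone ring C. With ring C open, C2 is the CH2 of an aryl benzyl ether flanked by O1 and ring B, and its C–H bonds are made hydridic by the O1 lone pair and the para 4'-oxygen. A rhodium carbene generated at C3 from a ring A diazoketone should insert into one of these enantiotopic C–H bonds under a chiral dirhodium carboxylate, forming C2–C3, closing ring C and setting 2S in one operation. The precursor is a 2-diazoacetyl ring A carrying the ring B–luteolin benzyl ether on O1, benzyl on O7 and triisopropylsilyl on O5, the flavone being complete and perbenzylated.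

Key step: step 13

Remarks on the chemistry (assumptions and design choices)
- Catalyst sense: which enantiomer of the catalyst gives 2S cannot be deduced safely from smaller 2-alkoxyaryl diazoketones; the sense of induction of Rh2(PTTL)4, dirhodium tetrakis[N-phthaloyl-tert-leucinate], is to be established on a model benzyl ether.
- O5 group: O5 carries triisopropylsilyl, not a smaller silyl group, because a silyl group on a phenol ortho to the enolising acetyl group can migrate to the enolate oxygen or be lost in the aqueous amine of the diazo transfer; the larger group also screens O5 from the carbene.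
- Ring B source: 3-bromo-4,5-dihydroxybenzaldehyde (commercial) is used, so that both ring B oxygens can be benzylated directly; a vanillin-type methyl ether would first need cleavage.
- Order of events: the flavone is finished before the biaryl coupling and the future C2 is carried as a benzylic alcohol, so that no free ring B aldehyde meets an aldol condensation and no flavone meets a hydride reagent.
- Biaryl axis: the C5'–C8'' axis has three small ortho substituents and is assumed to give no separable atropisomers.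
- Shorthand in names: "tetra-O-benzylluteolin-8-yl" = 5,7-bis(benzyloxy)-2-[3,4-bis(benzyloxy)phenyl]-4-oxo-4H-chromen-8-yl.

Step 1
Reactants: 1 2,4,6-trihydroxyacetophenone
Product: 2 1-[2,4-bis(benzyloxy)-6-hydroxyphenyl]ethan-1-one
Conditions: BnBr (2.1 equiv), K2CO3 (2.2 equiv), DMF, rt to 60 °C
Reagents that add atoms: benzyl bromide, BrCc1ccccc1
Why: Williamson etherification should take the para hydroxyl and one ortho hydroxyl, the last ortho hydroxyl staying free because it is locked in a hydrogen bond to the acetyl carbonyl.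

Step 2
Reactants: 2 1-[2,4-bis(benzyloxy)-6-hydroxyphenyl]ethan-1-one
Product: 3 1-[4,6-bis(benzyloxy)-2-hydroxy-3-iodophenyl]ethan-1-one
Conditions: BnMe3N·ICl2 (1.05 equiv), NaHCO3, CH2Cl2/MeOH, rt
Reagents that add atoms: benzyltrimethylammonium dichloroiodate, C[N+](C)(C)Cc1ccccc1.Cl[I-]Cl
Why: Electrophilic aromatic iodination of a chelated phenol with this reagent should go ortho to the free hydroxyl, the position that later becomes C8 of the flavone.

Step 3
Reactants: 3 1-[4,6-bis(benzyloxy)-2-hydroxy-3-iodophenyl]ethan-1-one; 4 3,4-bis(benzyloxy)benzaldehyde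
Product: 5 (E)-1-[4,6-bis(benzyloxy)-2-hydroxy-3-iodophenyl]-3-[3,4-bis(benzyloxy)phenyl]prop-2-en-1-one
Conditions: KOH (50% aq.), EtOH/THF, rt
Reagents that add atoms: none
Why: Claisen–Schmidt condensation of the methyl ketone with a non-enolisable aldehyde should give the conjugated enone, the E geometry following from the reversible aldol and elimination steps.

Step 4
Reactants: 5 (E)-1-[4,6-bis(benzyloxy)-2-hydroxy-3-iodophenyl]-3-[3,4-bis(benzyloxy)phenyl]prop-2-en-1-one
Product: 6 5,7-bis(benzyloxy)-2-[3,4-bis(benzyloxy)phenyl]-8-iodo-4H-chromen-4-one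
Conditions: I2 (0.1 equiv), DMSO, 130 °C
Reagents that add atoms: none
Why: Iodine-catalysed oxidative cyclisation of a 2'-hydroxychalcone with DMSO as terminal oxidant should give the flavone, and the aryl iodide next to the cyclising hydroxyl is carried through to C8.

Step 5
Reactants: 7 3-bromo-4,5-dihydroxybenzaldehyde
Product: 8 3,4-bis(benzyloxy)-5-bromobenzaldehyde
Conditions: BnBr (2.3 equiv), K2CO3, DMF, 60 °C
Reagents that add atoms: benzyl bromide, BrCc1ccccc1
Why: Williamson etherification of both catechol hydroxyls should be complete with a slight excess of halide.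

Step 6
Reactants: 8 3,4-bis(benzyloxy)-5-bromobenzaldehyde
Product: 9 [3,4-bis(benzyloxy)-5-bromophenyl]methanol
Conditions: NaBH4, THF/MeOH, 0 °C
Reagents that add atoms: none
Why: Borohydride reduction of the aldehyde should be clean at this stage, where no other carbonyl group is present.

Step 7
Reactants: 9 [3,4-bis(benzyloxy)-5-bromophenyl]methanol
Product: 10 [3,4-bis(benzyloxy)-5-(4,4,5,5-tetramethyl-1,3,2-dioxaborolan-2-yl)phenyl]methanol
Conditions: B2pin2 (1.3 equiv), Pd(dppf)Cl2 (5 mol%), KOAc, 1,4-dioxane, 90 °C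
Reagents that add atoms: bis(pinacolato)diboron, CC1(C)OB(OC1(C)C)B1OC(C)(C)C(C)(C)O1
Why: Miyaura borylation of the aryl bromide under acetate base should leave the free benzylic alcohol and the benzyl ethers untouched.

Step 8
Reactants: 6 5,7-bis(benzyloxy)-2-[3,4-bis(benzyloxy)phenyl]-8-iodo-4H-chromen-4-one; 10 [3,4-bis(benzyloxy)-5-(4,4,5,5-tetramethyl-1,3,2-dioxaborolan-2-yl)phenyl]methanol
Product: 11 5,7-bis(benzyloxy)-2-[3,4-bis(benzyloxy)phenyl]-8-[2,3-bis(benzyloxy)-5-(hydroxymethyl)phenyl]-4H-chromen-4-one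
Conditions: Pd(OAc)2 (5 mol%), SPhos (10 mol%), K3PO4, toluene/H2O (10:1), 90 °C
Reagents that add atoms: none
Why: Suzuki–Miyaura coupling of 8-iodo-5,7-dialkoxyflavones with ortho-alkoxyarylboron reagents is the standard way to biflavone-type axes, and the dialkylbiarylphosphine should carry reductive elimination at the tri-ortho-substituted bond.

Step 9
Reactants: 1 2,4,6-trihydroxyacetophenone
Product: 12 1-[4-(benzyloxy)-2,6-dihydroxyphenyl]ethan-1-one
Conditions: BnBr (1.0 equiv), K2CO3 (1.0 equiv), DMF, 0 °C to rt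
Reagents that add atoms: benzyl bromide, BrCc1ccccc1
Why: Williamson etherification with one equivalent of halide should fall mainly on the para hydroxyl, the most acidic and least hindered one, and any dibenzyl ether formed is compound 2 and is not lost.

Step 10
Reactants: 11 5,7-bis(benzyloxy)-2-[3,4-bis(benzyloxy)phenyl]-8-[2,3-bis(benzyloxy)-5-(hydroxymethyl)phenyl]-4H-chromen-4-one; 12 1-[4-(benzyloxy)-2,6-dihydroxyphenyl]ethan-1-one
Product: 13 1-[4-(benzyloxy)-2-{[3,4-bis(benzyloxy)-5-(tetra-O-benzylluteolin-8-yl)phenyl]methoxy}-6-hydroxyphenyl]ethan-1-one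
Conditions: PPh3, DIAD, THF, 0 °C to rt (12 in 1.5-fold excess)
Reagents that add atoms: none
Why: Mitsunobu etherification of a primary benzylic alcohol with an acidic phenol should stop at the monoether, since the two hydroxyls of 12 are equivalent and the one that remains is chelated to the carbonyl.

Step 11
Reactants: 13 1-[4-(benzyloxy)-2-{[3,4-bis(benzyloxy)-5-(tetra-O-benzylluteolin-8-yl)phenyl]methoxy}-6-hydroxyphenyl]ethan-1-one
Product: 14 1-[4-(benzyloxy)-2-{[3,4-bis(benzyloxy)-5-(tetra-O-benzylluteolin-8-yl)phenyl]methoxy}-6-[(triisopropylsilyl)oxy]phenyl]ethan-1-one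
Conditions: TIPSOTf (1.3 equiv), 2,6-lutidine, CH2Cl2, 0 °C to rt
Reagents that add atoms: triisopropylsilyl trifluoromethanesulfonate, CC(C)[Si](OS(=O)(=O)C(F)(F)F)(C(C)C)C(C)C
Why: O-Silylation with a silyl triflate should overcome the hydrogen bond of the chelated phenol, while 2,6-lutidine is too weak a base to enolise the ketone.

Step 12
Reactants: 14 1-[4-(benzyloxy)-2-{[3,4-bis(benzyloxy)-5-(tetra-O-benzylluteolin-8-yl)phenyl]methoxy}-6-[(triisopropylsilyl)oxy]phenyl]ethan-1-one
Product: 17 1-[4-(benzyloxy)-2-{[3,4-bis(benzyloxy)-5-(tetra-O-benzylluteolin-8-yl)phenyl]methoxy}-6-[(triisopropylsilyl)oxy]phenyl]-2-diazoethan-1-one, via lithium enolate 15 (not isolated), via trifluoroacetyl diketone 16 (not isolated)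
Conditions: LiHMDS (1.1 equiv), THF, –78 °C; CF3CO2CH2CF3 (1.3 equiv), –78 °C; aq. NH4Cl work-up; then p-ABSA (1.5 equiv), Et3N (1.5 equiv), H2O (1 equiv), MeCN/THF, rt
Reagents that add atoms: 4-acetamidobenzenesulfonyl azide (p-ABSA), CC(=O)Nc1ccc(cc1)S(=O)(=O)N=[N+]=[N-]; 2,2,2-trifluoroethyl trifluoroacetate, O=C(OCC(F)(F)F)C(F)(F)F (its trifluoroacetyl group is held only by intermediate 16)
Why: Detrifluoroacetylative diazo transfer should work because Claisen trifluoroacetylation of the kinetic methyl enolate activates the CH2 group for Regitz diazo transfer, after which the trifluoroacetyl group leaves on the sulfonamide nitrogen to give the terminal diazoketone.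

Step 13
Reactants: 17 1-[4-(benzyloxy)-2-{[3,4-bis(benzyloxy)-5-(tetra-O-benzylluteolin-8-yl)phenyl]methoxy}-6-[(triisopropylsilyl)oxy]phenyl]-2-diazoethan-1-one
Product: 18 (2S)-7-(benzyloxy)-2-[3,4-bis(benzyloxy)-5-(tetra-O-benzylluteolin-8-yl)phenyl]-5-[(triisopropylsilyl)oxy]chroman-4-one
Conditions: Rh2(PTTL)4 (2 mol%; the enantiomer that gives the 2S configuration), 4 Å MS, CH2Cl2, –20 to 0 °C, 17 added over 3 h (final 0.005 M)
Reagents that add atoms: none
Why: Rh2(PTTL)4 should expel N2 from 17 to give an electrophilic acyl carbene on divalent rhodium at C3, which inserts into one C–H of the O1–CH2–ring B group through a concerted but asynchronous three-centre transition state, with the developing cationic character at C2 delocalised onto O1 and, through ring B, onto O4'. The closest known reaction type is the intramolecular C–H insertion of 2-alkoxyaryl α-diazoketones to chroman-4-ones under chiral dirhodium carboxylates. Ring C closes by 1,6-insertion to a six-membered ring: the position that would give the usual five-membered ring is occupied by O1, which has no hydrogen, so the benzylic CH2 one atom further out is the nearest C–H donor. C2 is set under catalyst control, since the chiral cavity formed by the four N-phthaloyl tert-leucinate ligands should admit only one of the two enantiotopic hydrogens to the carbene, giving 2S. The step needs site selectivity, which the substrate secures because O5 bears a triisopropylsilyl group with no C–H on a carbon bonded to oxygen, the O7 benzyl CH2 is held away by its para geometry and every other benzyl ether would need a ring of eleven or more atoms, while slow addition at low temperature keeps intermolecular reactions down. It also needs chemoselectivity against attack of O1 on the carbene (oxonium ylide, then 1,2-benzyl shift with ring contraction), which the crowded ligand sphere, the weak donor character of the acyl-conjugated O1 and the twist forced on the acyl group by the bulky O5 substituent should disfavour.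

Step 14
Reactants: 18 (2S)-7-(benzyloxy)-2-[3,4-bis(benzyloxy)-5-(tetra-O-benzylluteolin-8-yl)phenyl]-5-[(triisopropylsilyl)oxy]chroman-4-one
Product: 19 (2S)-7-(benzyloxy)-2-[3,4-bis(benzyloxy)-5-(tetra-O-benzylluteolin-8-yl)phenyl]-5-hydroxychroman-4-one
Conditions: TBAF (1.2 equiv), AcOH (1.5 equiv), THF, 0 °C
Reagents that add atoms: none
Why: Fluoride-induced cleavage of the aryl silyl ether is fast because the phenoxide is stabilised by the ortho carbonyl, and the acetic acid buffer should prevent base-induced retro-oxa-Michael opening of ring C, so C2 keeps its configuration.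

Step 15
Reactants: 19 (2S)-7-(benzyloxy)-2-[3,4-bis(benzyloxy)-5-(tetra-O-benzylluteolin-8-yl)phenyl]-5-hydroxychroman-4-one
Product: 20 (2S)-2-[3,4-dihydroxy-5-(luteolin-8-yl)phenyl]-5,7-dihydroxychroman-4-one (CNP0224656.1)
Conditions: H2 (1 atm), 10% Pd/C, THF/MeOH, rt, stopped when uptake ends
Reagents that add atoms: none
Why: Catalytic hydrogenolysis under neutral conditions should remove the seven aryl benzyl ethers well before the flavone C2=C3 bond or the cyclic O1–C2 benzylic ether react, and offers no pathway that epimerises C2.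

Compound list
1 | 2,4,6-trihydroxyacetophenone (phloroacetophenone) | CC(=O)c1c(O)cc(O)cc1O | starting material
2 | 1-[2,4-bis(benzyloxy)-6-hydroxyphenyl]ethan-1-one | CC(=O)c1c(O)cc(OCc2ccccc2)cc1OCc1ccccc1 | intermediate
3 | 1-[4,6-bis(benzyloxy)-2-hydroxy-3-iodophenyl]ethan-1-one | CC(=O)c1c(O)c(I)c(OCc2ccccc2)cc1OCc1ccccc1 | intermediate
4 | 3,4-bis(benzyloxy)benzaldehyde | O=Cc1ccc(OCc2ccccc2)c(OCc2ccccc2)c1 | starting material
5 | (E)-1-[4,6-bis(benzyloxy)-2-hydroxy-3-iodophenyl]-3-[3,4-bis(benzyloxy)phenyl]prop-2-en-1-one | O=C(/C=C/c1ccc(OCc2ccccc2)c(OCc2ccccc2)c1)c1c(O)c(I)c(OCc2ccccc2)cc1OCc1ccccc1 | intermediate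
6 | 5,7-bis(benzyloxy)-2-[3,4-bis(benzyloxy)phenyl]-8-iodo-4H-chromen-4-one | O=c1cc(-c2ccc(OCc3ccccc3)c(OCc3ccccc3)c2)oc2c(I)c(OCc3ccccc3)cc(OCc3ccccc3)c12 | intermediate
7 | 3-bromo-4,5-dihydroxybenzaldehyde | O=Cc1cc(O)c(O)c(Br)c1 | starting material
8 | 3,4-bis(benzyloxy)-5-bromobenzaldehyde | O=Cc1cc(OCc2ccccc2)c(OCc2ccccc2)c(Br)c1 | intermediate
9 | [3,4-bis(benzyloxy)-5-bromophenyl]methanol | OCc1cc(OCc2ccccc2)c(OCc2ccccc2)c(Br)c1 | intermediate
10 | [3,4-bis(benzyloxy)-5-(4,4,5,5-tetramethyl-1,3,2-dioxaborolan-2-yl)phenyl]methanol | OCc1cc(OCc2ccccc2)c(OCc2ccccc2)c(B2OC(C)(C)C(C)(C)O2)c1 | intermediate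
11 | 5,7-bis(benzyloxy)-2-[3,4-bis(benzyloxy)phenyl]-8-[2,3-bis(benzyloxy)-5-(hydroxymethyl)phenyl]-4H-chromen-4-one | OCc1cc(OCc2ccccc2)c(OCc2ccccc2)c(-c2c(OCc3ccccc3)cc(OCc3ccccc3)c3c(=O)cc(-c4ccc(OCc5ccccc5)c(OCc5ccccc5)c4)oc23)c1 | intermediate
12 | 1-[4-(benzyloxy)-2,6-dihydroxyphenyl]ethan-1-one | CC(=O)c1c(O)cc(OCc2ccccc2)cc1O | intermediate
13 | 1-[4-(benzyloxy)-2-{[3,4-bis(benzyloxy)-5-(tetra-O-benzylluteolin-8-yl)phenyl]methoxy}-6-hydroxyphenyl]ethan-1-one | CC(=O)c1c(O)cc(OCc2ccccc2)cc1OCc1cc(OCc2ccccc2)c(OCc2ccccc2)c(-c2c(OCc3ccccc3)cc(OCc3ccccc3)c3c(=O)cc(-c4ccc(OCc5ccccc5)c(OCc5ccccc5)c4)oc23)c1 | intermediate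
14 | 1-[4-(benzyloxy)-2-{[3,4-bis(benzyloxy)-5-(tetra-O-benzylluteolin-8-yl)phenyl]methoxy}-6-[(triisopropylsilyl)oxy]phenyl]ethan-1-one | CC(=O)c1c(O[Si](C(C)C)(C(C)C)C(C)C)cc(OCc2ccccc2)cc1OCc1cc(OCc2ccccc2)c(OCc2ccccc2)c(-c2c(OCc3ccccc3)cc(OCc3ccccc3)c3c(=O)cc(-c4ccc(OCc5ccccc5)c(OCc5ccccc5)c4)oc23)c1 | intermediate
15 | lithium enolate of 14 | C=C(O[Li])c1c(O[Si](C(C)C)(C(C)C)C(C)C)cc(OCc2ccccc2)cc1OCc1cc(OCc2ccccc2)c(OCc2ccccc2)c(-c2c(OCc3ccccc3)cc(OCc3ccccc3)c3c(=O)cc(-c4ccc(OCc5ccccc5)c(OCc5ccccc5)c4)oc23)c1 | intermediate (not isolated)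
16 | 1-[4-(benzyloxy)-2-{[3,4-bis(benzyloxy)-5-(tetra-O-benzylluteolin-8-yl)phenyl]methoxy}-6-[(triisopropylsilyl)oxy]phenyl]-4,4,4-trifluorobutane-1,3-dione | O=C(CC(=O)C(F)(F)F)c1c(O[Si](C(C)C)(C(C)C)C(C)C)cc(OCc2ccccc2)cc1OCc1cc(OCc2ccccc2)c(OCc2ccccc2)c(-c2c(OCc3ccccc3)cc(OCc3ccccc3)c3c(=O)cc(-c4ccc(OCc5ccccc5)c(OCc5ccccc5)c4)oc23)c1 | intermediate (not isolated)
17 | 1-[4-(benzyloxy)-2-{[3,4-bis(benzyloxy)-5-(tetra-O-benzylluteolin-8-yl)phenyl]methoxy}-6-[(triisopropylsilyl)oxy]phenyl]-2-diazoethan-1-one | [N-]=[N+]=CC(=O)c1c(O[Si](C(C)C)(C(C)C)C(C)C)cc(OCc2ccccc2)cc1OCc1cc(OCc2ccccc2)c(OCc2ccccc2)c(-c2c(OCc3ccccc3)cc(OCc3ccccc3)c3c(=O)cc(-c4ccc(OCc5ccccc5)c(OCc5ccccc5)c4)oc23)c1 | intermediate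
18 | (2S)-7-(benzyloxy)-2-[3,4-bis(benzyloxy)-5-(tetra-O-benzylluteolin-8-yl)phenyl]-5-[(triisopropylsilyl)oxy]chroman-4-one | O=C1C[C@@H](c2cc(OCc3ccccc3)c(OCc3ccccc3)c(-c3c(OCc4ccccc4)cc(OCc4ccccc4)c4c(=O)cc(-c5ccc(OCc6ccccc6)c(OCc6ccccc6)c5)oc34)c2)Oc2cc(OCc3ccccc3)cc(O[Si](C(C)C)(C(C)C)C(C)C)c21 | intermediate
19 | (2S)-7-(benzyloxy)-2-[3,4-bis(benzyloxy)-5-(tetra-O-benzylluteolin-8-yl)phenyl]-5-hydroxychroman-4-one | O=C1C[C@@H](c2cc(OCc3ccccc3)c(OCc3ccccc3)c(-c3c(OCc4ccccc4)cc(OCc4ccccc4)c4c(=O)cc(-c5ccc(OCc6ccccc6)c(OCc6ccccc6)c5)oc34)c2)Oc2cc(OCc3ccccc3)cc(O)c21 | intermediate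
20 | (2S)-2-[3,4-dihydroxy-5-(luteolin-8-yl)phenyl]-5,7-dihydroxychroman-4-one, luteolin-8-yl being 2-(3,4-dihydroxyphenyl)-5,7-dihydroxy-4-oxo-4H-chromen-8-yl (CNP0224656.1) | O=C1C[C@@H](c2cc(O)c(O)c(-c3c(O)cc(O)c4c(=O)cc(-c5ccc(O)c(O)c5)oc34)c2)Oc2cc(O)cc(O)c21 | target

Total step count: 15.
Longest linear sequence: 11 steps (steps 1, 2, 3, 4, 8, 10, 11, 12, 13, 14, 15).

Steps most likely to fail

Step 13. The carbene may be captured by O1 to form an oxonium ylide that rearranges by benzyl shift with ring contraction, or the insertion may discriminate poorly between the two enantiotopic hydrogens. The fallback gives up the carbene and closes ring C by oxa-Michael addition followed by resolution. It sets out from 11 (with 2) and comes back at 20.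
- Oxidation of 11 with MnO2 in CH2Cl2 should give 3,4-bis(benzyloxy)-5-(tetra-O-benzylluteolin-8-yl)benzaldehyde F1.
- Claisen–Schmidt condensation of F1 with acetophenone 2 (KOH, EtOH/THF, rt) should give (E)-1-[2,4-bis(benzyloxy)-6-hydroxyphenyl]-3-[3,4-bis(benzyloxy)-5-(tetra-O-benzylluteolin-8-yl)phenyl]prop-2-en-1-one F2.
- NaOAc in refluxing EtOH/THF should close ring C to racemic 5,7-bis(benzyloxy)-2-[3,4-bis(benzyloxy)-5-(tetra-O-benzylluteolin-8-yl)phenyl]chroman-4-one F3.
- Preparative HPLC on an amylose tris(3,5-dimethylphenylcarbamate) phase should deliver (2S)-5,7-bis(benzyloxy)-2-[3,4-bis(benzyloxy)-5-(tetra-O-benzylluteolin-8-yl)phenyl]chroman-4-one F4; the 2R half of F3 is re-equilibrated through F2 with base and recycled.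
- Hydrogenolysis of F4 under the conditions of step 15 then gives 20.

Step 12. The silyl group may migrate from O5 to the enolate oxygen, the enolate may add to the flavone of a second molecule, or the aryl silyl ether may be lost in the aqueous amine of the transfer stage. The fallback avoids both the lithium enolate and aqueous base. It sets out from 14 and comes back at 17.
- Soft enolisation with TMSOTf/Et3N in CH2Cl2 at 0 °C should give the trimethylsilyl enol ether of 14 F5.
- NBS in THF at –78 °C should convert F5 into 1-[4-(benzyloxy)-2-{[3,4-bis(benzyloxy)-5-(tetra-O-benzylluteolin-8-yl)phenyl]methoxy}-6-[(triisopropylsilyl)oxy]phenyl]-2-bromoethan-1-one F6.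
- N,N'-Ditosylhydrazine and DBU in THF at 0 °C (N-alkylation, then twofold loss of sulfinate) should turn F6 into 17.

Step 8. Protodeboronation of the electron-rich boronate and reduction of the iodide may outrun a slow transmetalation at the tri-ortho-substituted axis. The fallback is a base-free Negishi coupling with an arylzinc reagent. It sets out from 9 (with 6) and comes back at 11.
- TBSCl and imidazole in DMF should give {[3,4-bis(benzyloxy)-5-bromophenyl]methoxy}(tert-butyl)dimethylsilane F7.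
- Bromine–lithium exchange with n-BuLi in THF at –78 °C should give the aryllithium of F7 F8.
- ZnCl2 should transmetalate F8 to the arylzinc chloride of F7 F9.
- Coupling of F9 with 6 (Pd2(dba)3 2.5 mol%, SPhos, THF, 60 °C) should give the tert-butyldimethylsilyl ether of 11 F10.
- TBAF/AcOH in THF should release 11 from F10.

Further compounds
F1 | step 13 | 3,4-bis(benzyloxy)-5-(tetra-O-benzylluteolin-8-yl)benzaldehyde | O=Cc1cc(OCc2ccccc2)c(OCc2ccccc2)c(-c2c(OCc3ccccc3)cc(OCc3ccccc3)c3c(=O)cc(-c4ccc(OCc5ccccc5)c(OCc5ccccc5)c4)oc23)c1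
F2 | step 13 | (E)-1-[2,4-bis(benzyloxy)-6-hydroxyphenyl]-3-[3,4-bis(benzyloxy)-5-(tetra-O-benzylluteolin-8-yl)phenyl]prop-2-en-1-one | O=C(/C=C/c1cc(OCc2ccccc2)c(OCc2ccccc2)c(-c2c(OCc3ccccc3)cc(OCc3ccccc3)c3c(=O)cc(-c4ccc(OCc5ccccc5)c(OCc5ccccc5)c4)oc23)c1)c1c(O)cc(OCc2ccccc2)cc1OCc1ccccc1
F3 | step 13 | racemic 5,7-bis(benzyloxy)-2-[3,4-bis(benzyloxy)-5-(tetra-O-benzylluteolin-8-yl)phenyl]chroman-4-one | O=C1CC(c2cc(OCc3ccccc3)c(OCc3ccccc3)c(-c3c(OCc4ccccc4)cc(OCc4ccccc4)c4c(=O)cc(-c5ccc(OCc6ccccc6)c(OCc6ccccc6)c5)oc34)c2)Oc2cc(OCc3ccccc3)cc(OCc3ccccc3)c21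
F4 | step 13 | (2S)-5,7-bis(benzyloxy)-2-[3,4-bis(benzyloxy)-5-(tetra-O-benzylluteolin-8-yl)phenyl]chroman-4-one | O=C1C[C@@H](c2cc(OCc3ccccc3)c(OCc3ccccc3)c(-c3c(OCc4ccccc4)cc(OCc4ccccc4)c4c(=O)cc(-c5ccc(OCc6ccccc6)c(OCc6ccccc6)c5)oc34)c2)Oc2cc(OCc3ccccc3)cc(OCc3ccccc3)c21
F5 | step 12 | trimethylsilyl enol ether of 14 | C=C(O[Si](C)(C)C)c1c(O[Si](C(C)C)(C(C)C)C(C)C)cc(OCc2ccccc2)cc1OCc1cc(OCc2ccccc2)c(OCc2ccccc2)c(-c2c(OCc3ccccc3)cc(OCc3ccccc3)c3c(=O)cc(-c4ccc(OCc5ccccc5)c(OCc5ccccc5)c4)oc23)c1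
F6 | step 12 | 1-[4-(benzyloxy)-2-{[3,4-bis(benzyloxy)-5-(tetra-O-benzylluteolin-8-yl)phenyl]methoxy}-6-[(triisopropylsilyl)oxy]phenyl]-2-bromoethan-1-one | BrCC(=O)c1c(O[Si](C(C)C)(C(C)C)C(C)C)cc(OCc2ccccc2)cc1OCc1cc(OCc2ccccc2)c(OCc2ccccc2)c(-c2c(OCc3ccccc3)cc(OCc3ccccc3)c3c(=O)cc(-c4ccc(OCc5ccccc5)c(OCc5ccccc5)c4)oc23)c1
F7 | step 8 | {[3,4-bis(benzyloxy)-5-bromophenyl]methoxy}(tert-butyl)dimethylsilane | CC(C)(C)[Si](C)(C)OCc1cc(OCc2ccccc2)c(OCc2ccccc2)c(Br)c1
F8 | step 8 | aryllithium of F7, {2,3-bis(benzyloxy)-5-[(tert-butyldimethylsilyloxy)methyl]phenyl}lithium | [Li]c1cc(CO[Si](C)(C)C(C)(C)C)cc(OCc2ccccc2)c1OCc1ccccc1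
F9 | step 8 | arylzinc chloride of F7, {2,3-bis(benzyloxy)-5-[(tert-butyldimethylsilyloxy)methyl]phenyl}zinc chloride | Cl[Zn]c1cc(CO[Si](C)(C)C(C)(C)C)cc(OCc2ccccc2)c1OCc1ccccc1
F10 | step 8 | tert-butyldimethylsilyl ether of 11 | CC(C)(C)[Si](C)(C)OCc1cc(OCc2ccccc2)c(OCc2ccccc2)c(-c2c(OCc3ccccc3)cc(OCc3ccccc3)c3c(=O)cc(-c4ccc(OCc5ccccc5)c(OCc5ccccc5)c4)oc23)c1
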